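(All runs stem from a simulated flask from invented constants, and the scatter is random.)

Follow one substrate molecule.

- alpha: substrate 0.020 M; gas phase 0.70 mM (held); the very flask that is asked about, followed so far
- flask: substrate 0.020 M; gas phase 0.70 mM (held); time 40 min

alpha run (percent of the substrate charged)

| time / min | over-reaction product / % | target / % |
|---|---|---|
| 0.500 | 9.8 | 30.5 |
| 1.50 | 51.5 | 18.9 |
| 3.00 | 73.2 | 1.0 |
| 4.00 | 74.0 | 0 |
| 6.00 | 75.4 | 0 |
| 8.00 | 75.0 | 0 |

(readings scatter by 0.5 percentage points)

- at the start none of the gas phase is in solution
- the reaction counts as stopped when no species that holds the substrate changes by six tenths of a point or more over the second half of the time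

1. which holds at 40 min: what has brought the reaction to rest, or that it has not come to rest (all of the substrate has reacted / forward and back rates have come level / it is still moving)
2. how much over-reaction product there is at 40 min, in percent of the substrate charged

Where does it end? In the alpha run, which is this flask followed so far, over-reaction product levels at 74.8% of the charge while target reads 0%. So a quarter of the charge is unseen.

Is that quarter substrate, resting in balance with target? I test this with the ratio of target to the unseen part. In the alpha run it reads 0.511 at 0.500 min, 0.639 at 1.50 min and 0.0388 at 3.00 min. So it first climbs, then drops far lower, and from 4.00 min on target reads 0% beside the unseen part. In these readings I see no balance that holds target against that part. So I reckon that the substrate has reacted to the end, and that the unseen part is side product.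

Each molecule then has a fork: with gas towards target and over-reaction product, or off to side product. I call over-reaction product at rest over the unseen remainder the fork ratio, a selectivity factor. For the alpha run it is 2.97.

Will more come later? Target, the feed of over-reaction product, reads 0% at 8.00 min, so I expect 74.8% at 40 min.

The forecast says forward and back rates have come level and 75%: “The fast approach followed by a flat plateau reads as a balance between forward and back rates.” Our amounts lie close together, but we part on the ending.

    gas phase ⇌ dissolved gas, rate k1*(csat - [dissolved gas]) (kL = 0.860 s⁻¹)
    substrate + dissolved gas → target (k = 70.0 M⁻¹ s⁻¹)
    substrate → side product (k = 0.00760 s⁻¹)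
    dissolved gas + target → over-reaction product (k = 61.0 M⁻¹ s⁻¹)
    dissolved gas → decomposed reagent (k = 0.0170 s⁻¹)

At 40 min the flask gives 74.9%, and the ending is that all of the substrate has reacted. Substrate stands at 0% and side product at 25.1%. A neighbour flask with 0.034 M of substrate ends with 69.1% of over-reaction product and 30.9% of side product, so its fork ratio is 2.24, lower than the 2.97 read for this flask.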